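Atom labels used throughout: C1–C10 for the decalin (ring A = C1–C5, C10; ring B = C5–C10), C11–C16 for the chain, C17 for the methyl on C8, C20 for the methyl on C10, C2'–C5' for the butenolide.

## Structural features

The target is a C25 terpenoid on a cis-fused decalin. Ring A is saturated and holds the gem-dimethyl carbon C4; ring B holds the tetrasubstituted alkene C8=C9, with a methyl on C8 and the side chain on C9. The only stereocentres are the vicinal ring-fusion atoms C5 (a methine) and C10 (quaternary, methyl-bearing), with H and CH3 cis, (4aR,8aS) in ring nomenclature; C5 is wedged between C10 and the quaternary C4. From C9 an ethylene link (C11–C12) leads to C13, which carries a free hydroxymethyl group and starts an E,E-diene (C13=C14, C15=C16) conjugated at C16 with C4' of a furan-2(5H)-one. The fragile parts are this dienyl butenolide (acidic C5' hydrogens, Michael acceptor, sensitive to hydride, base and light), the primary allylic alcohol, and the tetrasubstituted alkene, which can migrate under acid. The real difficulty is the C5–C10 bond: it joins a neopentyl methine to a quaternary carbon, must be cis and of one absolute sense, and has no neighbouring functional group in the target. The key step uses the fact that C2–C3–C4(Me2)–C5–C6 is a 3,3-dimethylglutarate chain: with C6 as a lactone carbonyl tied through oxygen to C2, and C2 carrying the C1=C10 alkene, ring A and the C5–C10 bond form together in a sigmatropic ring contraction, and the dispensable C2 oxygen is the only stereochemical input. The carboxyl carbon C6 and the carbinol carbon C9 left on C5 and C10 are exactly the atoms from which ring B is closed later.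

## Logic of the disconnections

37 is cut between C16 and C4', giving 35 and 36. The hydride- and base-sensitive unsaturated lactone then enters in the last step, and an sp2–sp2 coupling keeps the C15=C16 geometry. The forward step must be mild enough for the free allylic alcohol and the γ-acidic lactone.

35 is traced through 34 (ester level at the future hydroxymethyl carbon) to 32 and 33 by cutting C13=C14. A phosphonate carbanion at C13 that carries the ester gives the trisubstituted alkene with the ester trans to C15, which is the required E arrangement. This removes the whole diene terminus in one step. The demand is E-selective olefination and a boronate that survives base and the later hydride reduction.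

32 is cut at C12–C13 into 30 and 31. 30 comes from 29, and 29 from 26 by excising the terminal alkene carbon (through 27 and 28). Alkylation of a stabilised carbanion by a primary iodide is the simplest way to join the chain to the bicycle. Substitution must beat elimination toward the allylic C11 hydrogens, and the alkene cleavage must spare C8=C9.

26 is opened at C8=C9 to 25. A reductive carbonyl coupling places the tetrasubstituted alkene exactly between the two former carbonyl carbons, so no regioisomeric alkene can arise. Ring B disappears and both stereocentres stay on ring A. The coupling must work at a neopentyl ketone and tolerate the allyl group.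

25 is returned to the alcohol level (24) and cut at C9–C11 into 21 and 22. C9 is then a non-enolisable aldehyde carbon on the quaternary C10. The nucleophile must choose this hindered aldehyde over the methyl ketone without base, which points to an allylboron reagent.

21 goes back through 20 to 19, which is cut at C6=C7 into 17 and 18. This brings in C7, C8 and C17 at once, and a single hydrogenation then saturates C6=C7 and C1=C2 and frees the C9 hydroxyl. The olefination has to proceed at a doubly neopentyl, epimerisable aldehyde without loss of the C5 configuration.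

17 is taken back through 16 to 15, and 15 is disconnected at C5–C10 with reconnection of C2 to the carboxyl oxygen, giving 12 (through 14 and 13). This is the most congested bond and it carries both stereocentres; a [3,3] shift turns them into one carbinol centre and one alkene geometry. The forward step needs a geometrically pure E alkene, an enantiopure C2 and a boat array that tolerates the crowding. The benzyl group on the C9 oxygen is kept because it is inert to amide base and leaves in the later hydrogenation.

12 is opened at the lactone C–O bond to 11, which comes from 10 by carbonyl reduction; 10 is cut at C1–C2 into 4 and 7. The carbinol centre is thus set by a catalytic reduction of an enone. The demands are facial selectivity in the reduction and acylation at the amide carbonyl only.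

4 comes from 3, and 3 from 1 by cutting C10–C20 and C1–I across the alkyne (through 2); 7 comes from 6 and 6 from 5. Syn carbometallation fixes the E geometry, and the symmetric anhydride already contains C2–C6 with the gem-dimethyl group. The carbometallation must be regio- and stereoselective.

## Other disconnections considered

Alternative 1: The cut is C4–C5, C9–C10 and C8–O at once, back to the acyclic (3E,7Z)-homofarnesol A1. The forward key step is a proton-initiated polyene cyclisation under a confined chiral Brønsted acid (or a BINOL-derived acid with SnCl4), which would give the tricyclic ether A2 with cis-fused rings A and B. In its favour, both rings and both stereocentres come from a linear chain in one catalytic step, and C11–C12 with an oxygen on C12 is already in place. On step count to the bicyclic core and on the side-chain handle it is better than the chosen plan, which spends several steps on ring B and the C12 iodide. Against it here: the cis fusion rests on a geometrically pure Z trisubstituted alkene in A1, which is harder to secure than the all-E chain. Z substrates are expected to cyclise through less ordered arrays, so the translation of alkene geometry into configuration is less certain than a concerted suprafacial shift through an enforced boat. The C8–O bond must then be eliminated toward C9 only, in competition with loss toward C7 or C17. On structure the two plans reach the same C12 alcohol stage; on mechanism the chosen plan is more predictable; on step economy the alternative would win if the ether-to-alkene step were regioselective.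

Alternative 2: The cut is C9–C10, back to the monocyclic keto alkynoate A3. Under catalytic KOtBu the more substituted enolate of the C1 ketone would add to C9 of the tethered ynoate (6-exo-dig conjugate addition) and give the cis-decalone A4 with an exocyclic C9=C11 enoate. In its favour, the quaternary C10, ring B and the C11–C12 carboxyl handle come in one step, and deconjugation into the ring would later merge the C8 epimers and both enoate geometries into the C8=C9 alkene. For ring B plus handle it is better in step economy than olefination, hydrogenation, allylation and carbonyl coupling. Against it here: A3 must already carry C5 as a single enantiomer, so absolute control needs a separate asymmetric step. The cis relationship of C5 and C10 depends on substrate-controlled facial selectivity of a reversible enolate addition, whereas the chosen plan fixes it by a tether. The C1 ketone must be removed afterwards and the deconjugation equilibrium is not assured. On structure both plans give a C12 oxygen handle; on mechanism the alternative is polar and reversible, the chosen one pericyclic and stereospecific.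

Alternative 3: The cut is C1–C10 and C4–C5, back to 2,6-dimethyl-1,4-benzoquinone A5 and allylidenecyclopropane A6. A proline-derived oxazaborolidine activated by HNTf2 would catalyse an enantioselective Diels–Alder reaction across a methyl-bearing quinone alkene and give the cis-fused enedione A7 with a spirocyclopropane at C4 as masked CMe2. In its favour, the cis fusion is guaranteed by suprafacial addition, equal to the chosen plan on this point. Both stereocentres come by catalyst control from two achiral partners in one convergent step, which is better than the chosen plan's reduction plus relay. Against it here: A7 needs heavy editing (two ring-B carbonyls, two alkenes, hydrogenolysis of the cyclopropane to the gem-dimethyl group). C5–H is α to the C6 ketone and can epimerise toward the trans dione, which endangers the centre the step has just set. The disubstituted diene terminus must bond to C5 next to the quaternary C10, a crowded union. On structure the alternative delivers ring B at once but in the wrong oxidation pattern; on step economy its gain at the start is likely lost in the adjustments.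

Key step: step 7

Remark: descriptors were checked atom by atom; the (6S,E)-lactone 12 leads through the boat array to (1R,2S)-15, which maps onto (4aR,8aS) in 37.
Remark: in step 6 the trisubstituted alkenyl group is assumed to act as the larger ketone substituent, hence the (R)-catalyst for the S carbinol; compounds 22, 31 and 33 are treated as purchased.

## Route

Step 1
Reactants: 1 prop-2-yn-1-ol (propargyl alcohol)
Product: 3 (2E)-3-iodo-2-methylprop-2-en-1-ol, via alkenylalane 2 (not isolated)
Conditions: AlMe3 (3 equiv), Cp2ZrCl2 (0.25 equiv), CH2Cl2, 0 °C to rt; then I2, THF, −30 to 0 °C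
Reagents that add atoms: trimethylaluminium, C[Al](C)C; iodine, II
Why: Zirconium-catalysed syn carboalumination of the terminal alkyne (Negishi type) puts CH3 on the internal carbon and aluminium on the terminal one; iodinolysis with retention fixes the E geometry (I cis to CH3), the later E geometry of C1=C10.

Step 2
Reactants: 3 (2E)-3-iodo-2-methylprop-2-en-1-ol
Product: 4 {[(2E)-3-iodo-2-methylprop-2-en-1-yl]oxy}methylbenzene
Conditions: NaH, BnBr, Bu4NI (cat.), THF, 0 °C to rt
Reagents that add atoms: benzyl bromide, BrCc1ccccc1
Why: Williamson etherification of the primary allylic alkoxide; the alkenyl iodide is inert to these conditions and the alkene geometry is untouched.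

Step 3
Reactants: 5 3,3-dimethylglutaric anhydride
Product: 6 5-methoxy-3,3-dimethyl-5-oxopentanoic acid
Conditions: MeOH, reflux
Reagents that add atoms: methanol, CO
Why: Alcoholysis of a symmetric cyclic anhydride gives one half ester only, so the two carboxyl ends (future C2 and C6) are differentiated in one operation.

Step 4
Reactants: 6 5-methoxy-3,3-dimethyl-5-oxopentanoic acid
Product: 7 methyl 5-[methoxy(methyl)amino]-3,3-dimethyl-5-oxopentanoate
Conditions: MeNH(OMe)·HCl, EDC·HCl, N-methylmorpholine, DMAP (cat.), CH2Cl2, 0 °C to rt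
Reagents that add atoms: N,O-dimethylhydroxylamine hydrochloride, CNOC.Cl
Why: Carbodiimide amide coupling of the free acid; the methyl ester is not touched, and the N-methoxy-N-methylamide prepares a ketone synthesis that stops after one addition.

Step 5
Reactants: 4 {[(2E)-3-iodo-2-methylprop-2-en-1-yl]oxy}methylbenzene; 7 methyl 5-[methoxy(methyl)amino]-3,3-dimethyl-5-oxopentanoate
Product: 10 methyl (6E)-8-(benzyloxy)-3,3,7-trimethyl-5-oxooct-6-enoate, via alkenyllithium 8 (not isolated), via lithium hemiaminal chelate 9 (not isolated)
Conditions: 4, t-BuLi (2.1 equiv), Et2O, −78 °C; then 7, THF, −78 to −40 °C; aq. NH4Cl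
Reagents that add atoms: none
Why: Iodine–lithium exchange proceeds with retention of alkene geometry, and the Weinreb ketone synthesis forms C1–C2; the amide is attacked in preference to the ester at −78 °C and the chelated adduct 9 prevents a second addition until work-up.

Step 6
Reactants: 10 methyl (6E)-8-(benzyloxy)-3,3,7-trimethyl-5-oxooct-6-enoate
Product: 12 (6S)-6-[(1E)-3-(benzyloxy)-2-methylprop-1-en-1-yl]-4,4-dimethyloxan-2-one, via hydroxy ester 11 (not isolated)
Conditions: (R)-2-methyl-CBS-oxazaborolidine (0.2 equiv), BH3·SMe2, THF, −30 °C; MeOH quench; then PPTS (cat.), PhMe, 50 °C, 4 Å sieves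
Reagents that add atoms: none
Why: Corey–Bakshi–Shibata reduction delivers hydride to the enone face that keeps the alkenyl group away from the catalyst, which should set C2 as S; the δ-hydroxy ester then lactonises under mild acid, helped by the gem-dimethyl group, without ionising the allylic C–O bond.

Step 7
Reactants: 12 (6S)-6-[(1E)-3-(benzyloxy)-2-methylprop-1-en-1-yl]-4,4-dimethyloxan-2-one
Product: 15 (1R,2S)-2-[(benzyloxy)methyl]-2,6,6-trimethylcyclohex-3-ene-1-carboxylic acid, via silyl ketene acetal 13 (not isolated), via silyl ester 14 (not isolated)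
Conditions: TBSCl (1.5 equiv), DMPU, THF, −78 °C, LiN(iPr)2 (1.3 equiv) added slowly; to rt; PhMe, 105 °C; then 1 M HCl, THF, rt
Reagents that add atoms: none
Why: O-Silylation of the lactone enolate as it forms gives the cyclic ketene acetal 13, a 1,5-diene along C5=C6–O–C2–C1=C10, which on heating undergoes a concerted suprafacial [3,3]-sigmatropic shift that forms C5–C10 as O–C2 breaks and gives silyl ester 14, hydrolysed to 15. The closest known reaction type is the Ireland–Claisen ring contraction of 6-alkenyl δ-lactone silyl ketene acetals to cyclohex-3-enecarboxylic acids. Ring A (C1, C2, C3, C4, C5, C10) closes inside the pericyclic event through a bicyclo[2.2.2]octane-like array, as a ring contraction and not as a separate polar cyclisation, and its C1=C2 alkene is necessarily cis. Because C3–C4 ties C2 to C5, only a boat-like array is possible, with the alkenyl group axial on C2. The configuration of C5 is set by the face of the ketene acetal to which the C2 substituent is tethered, that is by the 6S carbinol centre. The configuration of C10 is set by the same face together with the E geometry of C1=C10, which in the boat puts C9 (trans to C2) on the side of C6 and the C10 methyl on the side of C5–H, so carboxyl and CH2OBn end cis. The step needs diastereoselection and complete chirality transfer; both are secured by the tether, provided the alkene is geometrically pure, and enolisation can occur only at C5. The developing 1,3 contact between the C10 methyl and a C4 methyl raises the barrier, hence the heating, but no other pericyclic path competes.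

Step 8
Reactants: 15 (1R,2S)-2-[(benzyloxy)methyl]-2,6,6-trimethylcyclohex-3-ene-1-carboxylic acid
Product: 16 [(1R,2S)-2-[(benzyloxy)methyl]-2,6,6-trimethylcyclohex-3-en-1-yl]methanol
Conditions: LiAlH4, THF, 0 °C to reflux; then H2O, 15% aq. NaOH, H2O
Reagents that add atoms: none
Why: Hydride reduction of the hindered carboxylic acid to the primary alcohol; the carboxylate cannot enolise, so C5 is safe, and the alkene and benzyl ether are inert.

Step 9
Reactants: 16 [(1R,2S)-2-[(benzyloxy)methyl]-2,6,6-trimethylcyclohex-3-en-1-yl]methanol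
Product: 17 (1R,2S)-2-[(benzyloxy)methyl]-2,6,6-trimethylcyclohex-3-ene-1-carbaldehyde
Conditions: Dess–Martin periodinane, NaHCO3, CH2Cl2, 0 °C to rt
Reagents that add atoms: none
Why: Dess–Martin oxidation under buffered, non-basic conditions stops at the aldehyde and should leave the α-stereocentre C5 untouched; the aldehyde is used at once.

Step 10
Reactants: 17 (1R,2S)-2-[(benzyloxy)methyl]-2,6,6-trimethylcyclohex-3-ene-1-carbaldehyde; 18 diethyl (2-oxopropyl)phosphonate
Product: 19 (3E)-4-[(1R,2S)-2-[(benzyloxy)methyl]-2,6,6-trimethylcyclohex-3-en-1-yl]but-3-en-2-one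
Conditions: Ba(OH)2 (activated, 0.8 equiv), THF/H2O (40:1), rt
Reagents that add atoms: none
Why: Horner–Wadsworth–Emmons olefination with a β-ketophosphonate forms C6=C7 and brings in C7, C8 and C17; the weakly basic heterogeneous hydroxide is chosen to avoid enolisation of the hindered aldehyde at C5, and the geometry is irrelevant because the alkene is reduced next.

Step 11
Reactants: 19 (3E)-4-[(1R,2S)-2-[(benzyloxy)methyl]-2,6,6-trimethylcyclohex-3-en-1-yl]but-3-en-2-one
Product: 20 4-[(1R,2S)-2-(hydroxymethyl)-2,6,6-trimethylcyclohexyl]butan-2-one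
Conditions: H2 (1–3 atm), 10% Pd/C, EtOAc/EtOH, rt
Reagents that add atoms: none
Why: One catalytic hydrogenation saturates the enone C6=C7 and the ring alkene C1=C2 (no new stereocentre, both carbons become CH2) and hydrogenolyses the benzyl ether; the ketone is not reduced over palladium.

Step 12
Reactants: 20 4-[(1R,2S)-2-(hydroxymethyl)-2,6,6-trimethylcyclohexyl]butan-2-one
Product: 21 (1S,2R)-1,3,3-trimethyl-2-(3-oxobutyl)cyclohexane-1-carbaldehyde
Conditions: Dess–Martin periodinane, NaHCO3, CH2Cl2, 0 °C to rt
Reagents that add atoms: none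
Why: Dess–Martin oxidation of the neopentyl primary alcohol gives the C9 aldehyde, which has no α-hydrogen; neutral conditions avoid aldol closure between C7 and C9.

Step 13
Reactants: 21 (1S,2R)-1,3,3-trimethyl-2-(3-oxobutyl)cyclohexane-1-carbaldehyde; 22 4,4,5,5-tetramethyl-2-(prop-2-en-1-yl)-1,3,2-dioxaborolane (allylboronic acid pinacol ester)
Product: 24 4-[(1R,2S)-2-(1-hydroxybut-3-en-1-yl)-2,6,6-trimethylcyclohexyl]butan-2-one (both C9 epimers), via borate ester 23 (not isolated)
Conditions: 22 (1.5 equiv), CH2Cl2, rt to 40 °C; aq. NaHCO3 work-up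
Reagents that add atoms: none
Why: Uncatalysed allylboration through a closed six-membered transition state forms C9–C11 at the aldehyde only, because allylboronates do not add to unactivated ketones and no base is present; the new C9 centre is lost in the next step, so its configuration does not matter.

Step 14
Reactants: 24 4-[(1R,2S)-2-(1-hydroxybut-3-en-1-yl)-2,6,6-trimethylcyclohexyl]butan-2-one
Product: 25 1-[(1S,2R)-1,3,3-trimethyl-2-(3-oxobutyl)cyclohexyl]but-3-en-1-one
Conditions: Dess–Martin periodinane, NaHCO3, CH2Cl2, 0 °C
Reagents that add atoms: none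
Why: Dess–Martin oxidation of the secondary alcohol gives the 1,6-diketone; buffered conditions keep the β,γ-alkene out of conjugation.

Step 15
Reactants: 25 1-[(1S,2R)-1,3,3-trimethyl-2-(3-oxobutyl)cyclohexyl]but-3-en-1-one
Product: 26 (4aR,8aS)-2,5,5,8a-tetramethyl-1-(prop-2-en-1-yl)-3,4,4a,5,6,7,8,8a-octahydronaphthalene
Conditions: TiCl3(DME)1.5, Zn–Cu couple, DME, reflux; 25 added by syringe pump (high dilution)
Reagents that add atoms: none
Why: Intramolecular McMurry coupling joins C8 and C9 on low-valent titanium and removes both oxygens, closing ring B with the tetrasubstituted alkene fixed between the former carbonyl carbons; six-membered ring formation from 1,6-diketones is the favourable case and isolated alkenes are tolerated.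

Step 16
Reactants: 26 (4aR,8aS)-2,5,5,8a-tetramethyl-1-(prop-2-en-1-yl)-3,4,4a,5,6,7,8,8a-octahydronaphthalene
Product: 29 2-[(4aR,8aS)-2,5,5,8a-tetramethyl-3,4,4a,5,6,7,8,8a-octahydronaphthalen-1-yl]ethan-1-ol, via diol 27 (not isolated), via aldehyde 28 (not isolated)
Conditions: OsO4 (2 mol%), NaIO4, 2,6-lutidine, dioxane/H2O (3:1), rt; extractive work-up; then NaBH4, MeOH, 0 °C
Reagents that add atoms: sodium periodate, [Na+].[O-]I(=O)(=O)=O (oxygen passed on by catalytic osmium tetroxide, O=[Os](=O)(=O)=O)
Why: Lemieux–Johnson cleavage removes the terminal carbon of the monosubstituted alkene, which osmylates far faster than the shielded tetrasubstituted C8=C9; the β,γ-unsaturated aldehyde is reduced at once with borohydride so that the ring alkene cannot move into conjugation.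

Step 17
Reactants: 29 2-[(4aR,8aS)-2,5,5,8a-tetramethyl-3,4,4a,5,6,7,8,8a-octahydronaphthalen-1-yl]ethan-1-ol
Product: 30 (4aR,8aS)-1-(2-iodoethyl)-2,5,5,8a-tetramethyl-3,4,4a,5,6,7,8,8a-octahydronaphthalene
Conditions: I2, PPh3, imidazole, CH2Cl2, 0 °C to rt, dark
Reagents that add atoms: iodine, II
Why: Appel-type iodination of the unhindered primary alcohol by SN2 displacement of the oxyphosphonium group; buffered by imidazole, so the acid-sensitive alkene is safe.

Step 18
Reactants: 30 (4aR,8aS)-1-(2-iodoethyl)-2,5,5,8a-tetramethyl-3,4,4a,5,6,7,8,8a-octahydronaphthalene; 31 triethyl phosphonoacetate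
Product: 32 ethyl 2-(diethoxyphosphoryl)-4-[(4aR,8aS)-2,5,5,8a-tetramethyl-3,4,4a,5,6,7,8,8a-octahydronaphthalen-1-yl]butanoate (both C13 epimers)
Conditions: 31 (3 equiv), NaH (2.8 equiv), DMF/THF, 0 °C; then 30, 50 °C
Reagents that add atoms: none
Why: C-Alkylation of the soft, weakly basic phosphonoacetate anion by the primary iodide forms C12–C13; the excess of anion suppresses dialkylation and its low basicity disfavours elimination toward C11.

Step 19
Reactants: 32 ethyl 2-(diethoxyphosphoryl)-4-[(4aR,8aS)-2,5,5,8a-tetramethyl-3,4,4a,5,6,7,8,8a-octahydronaphthalen-1-yl]butanoate; 33 (2E)-3-(4,4,5,5-tetramethyl-1,3,2-dioxaborolan-2-yl)prop-2-enal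
Product: 34 ethyl (2E,4E)-2-{2-[(4aR,8aS)-2,5,5,8a-tetramethyl-3,4,4a,5,6,7,8,8a-octahydronaphthalen-1-yl]ethyl}-5-(4,4,5,5-tetramethyl-1,3,2-dioxaborolan-2-yl)penta-2,4-dienoate
Conditions: LiN(SiMe3)2 (1.05 equiv), THF, −78 °C; then 33, −78 °C to rt
Reagents that add atoms: none
Why: Horner–Wadsworth–Emmons olefination of an α-alkyl phosphonoacetate with an enal forms C13=C14 with the ester trans to C15 (E), favoured by reversible addition under lithium counter-ion; the C15=C16 geometry comes unchanged from 33.

Step 20
Reactants: 34 ethyl (2E,4E)-2-{2-[(4aR,8aS)-2,5,5,8a-tetramethyl-3,4,4a,5,6,7,8,8a-octahydronaphthalen-1-yl]ethyl}-5-(4,4,5,5-tetramethyl-1,3,2-dioxaborolan-2-yl)penta-2,4-dienoate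
Product: 35 (2E,4E)-2-{2-[(4aR,8aS)-2,5,5,8a-tetramethyl-3,4,4a,5,6,7,8,8a-octahydronaphthalen-1-yl]ethyl}-5-(4,4,5,5-tetramethyl-1,3,2-dioxaborolan-2-yl)penta-2,4-dien-1-ol
Conditions: iBu2AlH (2.5 equiv), CH2Cl2, −78 °C; aq. KNaC4H4O6 work-up
Reagents that add atoms: none
Why: 1,2-Reduction of the conjugated ester by the electrophilic aluminium hydride gives the allylic alcohol at low temperature, where the hindered pinacol boronate should not be attacked; this is done before the butenolide is present, so no lactone competes.

Step 21
Reactants: 35 (2E,4E)-2-{2-[(4aR,8aS)-2,5,5,8a-tetramethyl-3,4,4a,5,6,7,8,8a-octahydronaphthalen-1-yl]ethyl}-5-(4,4,5,5-tetramethyl-1,3,2-dioxaborolan-2-yl)penta-2,4-dien-1-ol; 36 4-bromofuran-2(5H)-one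
Product: 37 4-[(1E,3E)-4-(hydroxymethyl)-6-[(4aR,8aS)-2,5,5,8a-tetramethyl-3,4,4a,5,6,7,8,8a-octahydronaphthalen-1-yl]hexa-1,3-dien-1-yl]furan-2(5H)-one
Conditions: Pd(PPh3)4 (5 mol%), aq. K3PO4, THF, 45 °C, degassed, dark
Reagents that add atoms: none
Why: Suzuki–Miyaura coupling: zerovalent palladium inserts into the activated C4'–Br bond, the E-alkenylboronate transmetallates with retention and reductive elimination forms C16–C4'; the mild phosphate base and moderate temperature should spare the butenolide and the free alcohol.

## Compound list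

1 | prop-2-yn-1-ol | C#CCO | starting material
2 | (E)-[3-(dimethylalumanyloxy)-2-methylprop-1-en-1-yl]dimethylalumane | C[Al](C)OC/C(C)=C/[Al](C)C | intermediate
3 | (2E)-3-iodo-2-methylprop-2-en-1-ol | OC/C(C)=C/I | intermediate
4 | {[(2E)-3-iodo-2-methylprop-2-en-1-yl]oxy}methylbenzene | C/C(=C\I)COCc1ccccc1 | intermediate
5 | 3,3-dimethylglutaric anhydride | CC1(C)CC(=O)OC(=O)C1 | starting material
6 | 5-methoxy-3,3-dimethyl-5-oxopentanoic acid | COC(=O)CC(C)(C)CC(=O)O | intermediate
7 | methyl 5-[methoxy(methyl)amino]-3,3-dimethyl-5-oxopentanoate | COC(=O)CC(C)(C)CC(=O)N(C)OC | intermediate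
8 | [(1E)-3-(benzyloxy)-2-methylprop-1-en-1-yl]lithium | C/C(=C\[Li])COCc1ccccc1 | intermediate
9 | lithium alkoxide of methyl (6E)-8-(benzyloxy)-5-hydroxy-5-[methoxy(methyl)amino]-3,3,7-trimethyloct-6-enoate | COC(=O)CC(C)(C)CC(O[Li])(N(C)OC)/C=C(\C)COCc1ccccc1 | intermediate
10 | methyl (6E)-8-(benzyloxy)-3,3,7-trimethyl-5-oxooct-6-enoate | COC(=O)CC(C)(C)CC(=O)/C=C(\C)COCc1ccccc1 | intermediate
11 | methyl (5S,6E)-8-(benzyloxy)-5-hydroxy-3,3,7-trimethyloct-6-enoate | COC(=O)CC(C)(C)C[C@@H](/C=C(\C)COCc1ccccc1)O | intermediate
12 | (6S)-6-[(1E)-3-(benzyloxy)-2-methylprop-1-en-1-yl]-4,4-dimethyloxan-2-one | O=C1CC(C)(C)C[C@@H](/C=C(\C)COCc2ccccc2)O1 | intermediate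
13 | {[(2S)-2-[(1E)-3-(benzyloxy)-2-methylprop-1-en-1-yl]-4,4-dimethyl-3,4-dihydro-2H-pyran-6-yl]oxy}(tert-butyl)dimethylsilane | CC(C)(C)[Si](C)(C)OC1=CC(C)(C)C[C@@H](/C=C(\C)COCc2ccccc2)O1 | intermediate
14 | tert-butyldimethylsilyl (1R,2S)-2-[(benzyloxy)methyl]-2,6,6-trimethylcyclohex-3-ene-1-carboxylate | c1ccccc1COC[C@@]2(C)C=CCC(C)(C)[C@H]2C(=O)O[Si](C)(C)C(C)(C)C | intermediate
15 | (1R,2S)-2-[(benzyloxy)methyl]-2,6,6-trimethylcyclohex-3-ene-1-carboxylic acid | c1ccccc1COC[C@@]2(C)C=CCC(C)(C)[C@H]2C(=O)O | intermediate
16 | [(1R,2S)-2-[(benzyloxy)methyl]-2,6,6-trimethylcyclohex-3-en-1-yl]methanol | c1ccccc1COC[C@@]2(C)C=CCC(C)(C)[C@H]2CO | intermediate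
17 | (1R,2S)-2-[(benzyloxy)methyl]-2,6,6-trimethylcyclohex-3-ene-1-carbaldehyde | c1ccccc1COC[C@@]2(C)C=CCC(C)(C)[C@H]2C=O | intermediate
18 | diethyl (2-oxopropyl)phosphonate | CCOP(=O)(CC(C)=O)OCC | starting material
19 | (3E)-4-[(1R,2S)-2-[(benzyloxy)methyl]-2,6,6-trimethylcyclohex-3-en-1-yl]but-3-en-2-one | c1ccccc1COC[C@@]2(C)C=CCC(C)(C)[C@H]2/C=C/C(C)=O | intermediate
20 | 4-[(1R,2S)-2-(hydroxymethyl)-2,6,6-trimethylcyclohexyl]butan-2-one | OC[C@@]2(C)CCCC(C)(C)[C@H]2CCC(C)=O | intermediate
21 | (1S,2R)-1,3,3-trimethyl-2-(3-oxobutyl)cyclohexane-1-carbaldehyde | O=C[C@@]2(C)CCCC(C)(C)[C@H]2CCC(C)=O | intermediate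
22 | 4,4,5,5-tetramethyl-2-(prop-2-en-1-yl)-1,3,2-dioxaborolane | C=CCB1OC(C)(C)C(C)(C)O1 | starting material
23 | 4-[(1R,2S)-2-{1-[(4,4,5,5-tetramethyl-1,3,2-dioxaborolan-2-yl)oxy]but-3-en-1-yl}-2,6,6-trimethylcyclohexyl]butan-2-one (both C9 epimers) | C=CCC(OB3OC(C)(C)C(C)(C)O3)[C@@]2(C)CCCC(C)(C)[C@H]2CCC(C)=O | intermediate
24 | 4-[(1R,2S)-2-(1-hydroxybut-3-en-1-yl)-2,6,6-trimethylcyclohexyl]butan-2-one (both C9 epimers) | C=CCC(O)[C@@]2(C)CCCC(C)(C)[C@H]2CCC(C)=O | intermediate
25 | 1-[(1S,2R)-1,3,3-trimethyl-2-(3-oxobutyl)cyclohexyl]but-3-en-1-one | C=CCC(=O)[C@@]2(C)CCCC(C)(C)[C@H]2CCC(C)=O | intermediate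
26 | (4aR,8aS)-2,5,5,8a-tetramethyl-1-(prop-2-en-1-yl)-3,4,4a,5,6,7,8,8a-octahydronaphthalene | CC1=C(CC=C)[C@@]2(C)CCCC(C)(C)[C@H]2CC1 | intermediate
27 | 3-[(4aR,8aS)-2,5,5,8a-tetramethyl-3,4,4a,5,6,7,8,8a-octahydronaphthalen-1-yl]propane-1,2-diol (both epimers) | CC1=C(CC(O)CO)[C@@]2(C)CCCC(C)(C)[C@H]2CC1 | intermediate
28 | 2-[(4aR,8aS)-2,5,5,8a-tetramethyl-3,4,4a,5,6,7,8,8a-octahydronaphthalen-1-yl]acetaldehyde | CC1=C(CC=O)[C@@]2(C)CCCC(C)(C)[C@H]2CC1 | intermediate
29 | 2-[(4aR,8aS)-2,5,5,8a-tetramethyl-3,4,4a,5,6,7,8,8a-octahydronaphthalen-1-yl]ethan-1-ol | CC1=C(CCO)[C@@]2(C)CCCC(C)(C)[C@H]2CC1 | intermediate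
30 | (4aR,8aS)-1-(2-iodoethyl)-2,5,5,8a-tetramethyl-3,4,4a,5,6,7,8,8a-octahydronaphthalene | CC1=C(CCI)[C@@]2(C)CCCC(C)(C)[C@H]2CC1 | intermediate
31 | triethyl phosphonoacetate | CCOC(=O)CP(=O)(OCC)OCC | starting material
32 | ethyl 2-(diethoxyphosphoryl)-4-[(4aR,8aS)-2,5,5,8a-tetramethyl-3,4,4a,5,6,7,8,8a-octahydronaphthalen-1-yl]butanoate (both C13 epimers) | CC1=C(CCC(C(=O)OCC)P(=O)(OCC)OCC)[C@@]2(C)CCCC(C)(C)[C@H]2CC1 | intermediate
33 | (2E)-3-(4,4,5,5-tetramethyl-1,3,2-dioxaborolan-2-yl)prop-2-enal | O=C/C=C/B1OC(C)(C)C(C)(C)O1 | starting material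
34 | ethyl (2E,4E)-2-{2-[(4aR,8aS)-2,5,5,8a-tetramethyl-3,4,4a,5,6,7,8,8a-octahydronaphthalen-1-yl]ethyl}-5-(4,4,5,5-tetramethyl-1,3,2-dioxaborolan-2-yl)penta-2,4-dienoate | CC1=C(CC/C(=C\C=C\B3OC(C)(C)C(C)(C)O3)C(=O)OCC)[C@@]2(C)CCCC(C)(C)[C@H]2CC1 | intermediate
35 | (2E,4E)-2-{2-[(4aR,8aS)-2,5,5,8a-tetramethyl-3,4,4a,5,6,7,8,8a-octahydronaphthalen-1-yl]ethyl}-5-(4,4,5,5-tetramethyl-1,3,2-dioxaborolan-2-yl)penta-2,4-dien-1-ol | CC1=C(CC/C(=C\C=C\B3OC(C)(C)C(C)(C)O3)CO)[C@@]2(C)CCCC(C)(C)[C@H]2CC1 | intermediate
36 | 4-bromofuran-2(5H)-one | BrC1=CC(=O)OC1 | starting material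
37 | 4-[(1E,3E)-4-(hydroxymethyl)-6-[(4aR,8aS)-2,5,5,8a-tetramethyl-3,4,4a,5,6,7,8,8a-octahydronaphthalen-1-yl]hexa-1,3-dien-1-yl]furan-2(5H)-one | CC1=C(CC/C(=C\C=C\C2=CC(=O)OC2)CO)[C@@]2(C)CCCC(C)(C)[C@H]2CC1 | target

## Step count and least certain steps

Total: 21 steps. Longest linear sequence: 19 steps (steps 1, 2 and 5 to 21; the branch through steps 3, 4 and 5 to 21 is equally long).

Step 7 (key step). Most likely failure: slow enolisation and silylation at the neopentyl α-methylene, with ring opening or self-condensation of the enolate, and a raised barrier in the boat array where the C10 methyl is pressed against a C4 methyl, so that long heating leads to desilylation or decomposition instead of rearrangement. Fallback, from 4 back to 15: the same C5–C10 bond would be made through an untethered chair and ring A closed afterwards by metathesis. Iodide 4 is lithiated as in step 5 and acylated with N-methoxy-N-methylacetamide to give (3E)-5-(benzyloxy)-4-methylpent-3-en-2-one F1. Reduction with BH3·SMe2 under (S)-2-methyl-CBS-oxazaborolidine gives (2R,3E)-5-(benzyloxy)-4-methylpent-3-en-2-ol F2. In parallel, allylmagnesium bromide adds to 2,2-dimethyl-5-(propan-2-ylidene)-1,3-dioxane-4,6-dione to give 2,2-dimethyl-5-(2-methylpent-4-en-2-yl)-1,3-dioxane-4,6-dione F3, and hydrolysis with decarboxylation in hot aqueous pyridine gives 3,3-dimethylhex-5-enoic acid F4. DCC/DMAP esterification of F2 with F4 gives (2R,3E)-5-(benzyloxy)-4-methylpent-3-en-2-yl 3,3-dimethylhex-5-enoate F5. LiN(iPr)2 and TBSCl in THF/DMPU (Z ketene acetal), warming and acid hydrolysis should give (2R,3S,4E)-3-[(benzyloxy)methyl]-3-methyl-2-(2-methylpent-4-en-2-yl)hex-4-enoic acid F6 through a chair with the carbinol methyl equatorial. The second-generation Grubbs catalyst (H2IMes)(PCy3)Cl2Ru=CHPh then closes ring A between the propenyl and allyl groups with loss of propene and returns to 15.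

Step 6. Most likely failure: poor facial discrimination, because the neopentyl-type methylene chain and the trisubstituted alkenyl group may present similar bulk at the coordinated carbonyl, together with some hydroboration of the alkene. Fallback, from 7 and 8 back to 11: the carbinol centre would be set by C–C bond formation. Cp2Zr(H)Cl reduces the amide of 7 to methyl 3,3-dimethyl-5-oxopentanoate F7. Alkenyllithium 8 is transmetallated with ZnBr2 to [(1E)-3-(benzyloxy)-2-methylprop-1-en-1-yl]zinc bromide F8. Addition of F8 to F7 under a catalytic chiral amino alcohol (the 3-exo-morpholinoisoborneol antipode that gives the S carbinol, with a diamine to bind lithium salts) should give 11, which lactonises to 12 as in step 6.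

Step 10. Most likely failure: epimerisation at C5 by enolisation of aldehyde 17 while the olefination of this doubly neopentyl aldehyde is slow, or γ-deprotonation of 19. Fallback, from 15 back to 20: C6 stays tied to C9 in a cis-fused five-membered ring, where the cis fusion is the stable arrangement, and no base is used. Hydrogenation of 15 over Pd/C followed by TsOH (cat.) gives the cis lactone (3aS,7aR)-3a,7,7-trimethylhexahydro-2-benzofuran-1(3H)-one F9. iBu2AlH at −78 °C gives the lactol (3aS,7aR)-3a,7,7-trimethyloctahydro-2-benzofuran-1-ol F10. Neutral Wittig olefination with 1-(triphenylphosphoranylidene)propan-2-one in PhMe at 90 °C opens it to (3E)-4-[(1R,2S)-2-(hydroxymethyl)-2,6,6-trimethylcyclohexyl]but-3-en-2-one F11, and hydrogenation over Pd/C returns to 20.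

Step 15. Most likely failure: titanium-promoted migration of the allyl ketone alkene into conjugation or aldol-type closure before coupling, and incomplete deoxygenation at the neopentyl carbonyl. Fallback, from 25 back to 26: SmI2 in THF with t-BuOH effects a pinacol cyclisation to the cis diol (4aR,8aS)-2,5,5,8a-tetramethyl-1-(prop-2-en-1-yl)decahydronaphthalene-1,2-diol F12. Thiophosgene and DMAP convert it to the cyclic thiocarbonate F13. Corey–Winter fragmentation with 1,3-dimethyl-2-phenyl-1,3,2-diazaphospholidine at 40 °C then gives 26 by stereospecific syn elimination.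

Step 20. Most likely failure: hydride transfer to boron with loss of the C–B bond on work-up, or conjugate reduction of the dienoate. Fallback, from 32 to 37: tin replaces boron and the last coupling becomes base-free. Olefination of 32 with (2E)-3-(tributylstannyl)prop-2-enal F14 under the conditions of step 19 gives the stannyl dienoate F15. iBu2AlH gives the stannyl dienol F16, alkenylstannanes being inert to this hydride. Stille coupling of F16 with 36 (Pd2(dba)3, AsPh3, NMP, rt to 40 °C) gives 37.

## Further compounds

F1 | step 7 | (3E)-5-(benzyloxy)-4-methylpent-3-en-2-one | CC(=O)/C=C(\C)COCc1ccccc1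
F2 | step 7 | (2R,3E)-5-(benzyloxy)-4-methylpent-3-en-2-ol | O[C@H](C)/C=C(\C)COCc1ccccc1
F3 | step 7 | 2,2-dimethyl-5-(2-methylpent-4-en-2-yl)-1,3-dioxane-4,6-dione | CC1(C)OC(=O)C(C(C)(C)CC=C)C(=O)O1
F4 | step 7 | 3,3-dimethylhex-5-enoic acid | C=CCC(C)(C)CC(=O)O
F5 | step 7 | (2R,3E)-5-(benzyloxy)-4-methylpent-3-en-2-yl 3,3-dimethylhex-5-enoate | C=CCC(C)(C)CC(=O)O[C@H](C)/C=C(\C)COCc1ccccc1
F6 | step 7 | (2R,3S,4E)-3-[(benzyloxy)methyl]-3-methyl-2-(2-methylpent-4-en-2-yl)hex-4-enoic acid | c1ccccc1COC[C@@](C)(/C=C/C)[C@H](C(=O)O)C(C)(C)CC=C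
F7 | step 6 | methyl 3,3-dimethyl-5-oxopentanoate | COC(=O)CC(C)(C)CC=O
F8 | step 6 | [(1E)-3-(benzyloxy)-2-methylprop-1-en-1-yl]zinc bromide | C/C(=C\[Zn]Br)COCc1ccccc1
F9 | step 10 | (3aS,7aR)-3a,7,7-trimethylhexahydro-2-benzofuran-1(3H)-one | O1C[C@@]2(C)CCCC(C)(C)[C@H]2C1=O
F10 | step 10 | (3aS,7aR)-3a,7,7-trimethyloctahydro-2-benzofuran-1-ol (both anomers) | O1C[C@@]2(C)CCCC(C)(C)[C@H]2C1O
F11 | step 10 | (3E)-4-[(1R,2S)-2-(hydroxymethyl)-2,6,6-trimethylcyclohexyl]but-3-en-2-one | OC[C@@]2(C)CCCC(C)(C)[C@H]2/C=C/C(C)=O
F12 | step 15 | (4aR,8aS)-2,5,5,8a-tetramethyl-1-(prop-2-en-1-yl)decahydronaphthalene-1,2-diol (cis diol) | CC1(O)C(O)(CC=C)[C@@]2(C)CCCC(C)(C)[C@H]2CC1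
F13 | step 15 | cyclic thiocarbonate of F12 (1,3-dioxolane-2-thione fused at C8–C9) | CC14OC(=S)OC4(CC=C)[C@@]2(C)CCCC(C)(C)[C@H]2CC1
F14 | step 20 | (2E)-3-(tributylstannyl)prop-2-enal | CCCC[Sn](CCCC)(CCCC)/C=C/C=O
F15 | step 20 | ethyl (2E,4E)-2-{2-[(4aR,8aS)-2,5,5,8a-tetramethyl-3,4,4a,5,6,7,8,8a-octahydronaphthalen-1-yl]ethyl}-5-(tributylstannyl)penta-2,4-dienoate | CC1=C(CC/C(=C\C=C\[Sn](CCCC)(CCCC)CCCC)C(=O)OCC)[C@@]2(C)CCCC(C)(C)[C@H]2CC1
F16 | step 20 | (2E,4E)-2-{2-[(4aR,8aS)-2,5,5,8a-tetramethyl-3,4,4a,5,6,7,8,8a-octahydronaphthalen-1-yl]ethyl}-5-(tributylstannyl)penta-2,4-dien-1-ol | CC1=C(CC/C(=C\C=C\[Sn](CCCC)(CCCC)CCCC)CO)[C@@]2(C)CCCC(C)(C)[C@H]2CC1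
A1 | alternative 1 | (3E,7Z)-4,8,12-trimethyltrideca-3,7,11-trien-1-ol ((3E,7Z)-homofarnesol) | OCC/C=C(\C)CC/C=C(/C)CCC=C(C)C
A2 | alternative 1 | tricyclic ether with cis-fused rings A and B (dodecahydronaphtho[2,1-b]furan skeleton) | C[C@]12CC[C@@H]3C(C)(C)CCC[C@]3(C)[C@@H]1CCO2
A3 | alternative 2 | methyl 4-methyl-6-[(1S)-2,2,6-trimethyl-5-oxocyclohexyl]hex-2-ynoate (C8 and C10 as mixtures) | COC(=O)C#CC(C)CC[C@@H]1C(C)(C)CCC(=O)C1C
A4 | alternative 2 | cis-decalone with exocyclic C9=C11 enoate | COC(=O)C=C1C(C)CC[C@@H]2C(C)(C)CCC(=O)[C@]12C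
A5 | alternative 3 | 2,6-dimethyl-1,4-benzoquinone | CC1=CC(=O)C=C(C)C1=O
A6 | alternative 3 | (prop-2-en-1-ylidene)cyclopropane (allylidenecyclopropane) | C=CC=C1CC1
A7 | alternative 3 | cis-fused enedione adduct with C4 spirocyclopropane | CC1=CC(=O)[C@@H]2C3(CC3)C=CC[C@]2(C)C1=O
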